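**Retrosynthetic overview**
- Feature: in ring C the carbonyl carbon C4 is bonded only to C4a of ring A and to C3, the carbon that carries ring B. C4 is therefore cut out as carbon monoxide. C4a–C4 and C4–C3 are made together by a carbonylative Negishi coupling of a ring A aryl iodide, CO and a ring B benzylzinc chloride.
- Ring C is the only ring built, and it closes last. Only the oxygen on C8a carries a silyl group, so after its release C2 is added from DMF dimethyl acetal and O1–C2 closure can give only the 6-prenyl isoflavone.
- Ring A iodide: phloroglucinol → bis-MOM ether → lithiation between the two OMOM groups and prenylation → mirror-symmetric phenol with two equivalent ortho positions → mono-iodide → TBS ether.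
- Ring B zinc reagent: 3,4-dihydrocoumarin and MeMgBr give the 3-hydroxy-3-methylbutyl chain, followed by para-bromination, protection, hydroxymethylation, chloride formation and zinc insertion.
- Protecting groups: the phenols are aryl MOM ethers and the tertiary alcohol is a TES ether rather than an alkyl MOM ether. All of them then fall in acid mild enough for the prenyl group and the tertiary alcohol.

Key step: step 14

Remark: the target has no stereocentre, and its only alkene carries two identical methyl groups on one carbon, so no stereocontrol is needed.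

**Step 1**
Reactants: 1 phloroglucinol (anhydrous)
Product: 2 3,5-bis(methoxymethoxy)phenol
Conditions: MOMCl (2.0 equiv), i-Pr2NEt (2.2 equiv), DMF, 0 °C → rt; chromatography
Reagents that add atoms: chloromethyl methyl ether (MOMCl), COCCl
Why: Williamson-type O-alkylation of three equivalent phenols with two equivalents of the hard electrophile MOMCl should give the bis-ether as the main part of a statistical mixture, from which it is separated by polarity.

**Step 2**
Reactants: 2 3,5-bis(methoxymethoxy)phenol
Product: 3 [3,5-bis(methoxymethoxy)phenoxy]triisopropylsilane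
Conditions: TIPSCl, imidazole, DMF, rt
Reagents that add atoms: triisopropylsilyl chloride (TIPSCl), CC(C)[Si](Cl)(C(C)C)C(C)C
Why: Imidazole-promoted silylation caps the only free phenol with a group that withstands n-BuLi and shields its two neighbouring C–H positions in the metalation that follows.

**Step 3**
Reactants: 3 [3,5-bis(methoxymethoxy)phenoxy]triisopropylsilane; 4 prenyl bromide
Product: 6 triisopropyl[3,5-bis(methoxymethoxy)-4-(3-methylbut-2-en-1-yl)phenoxy]silane, via aryllithium 5 (not isolated)
Conditions: n-BuLi (1.1 equiv), THF, 0 °C; then 4, −78 °C → rt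
Reagents that add atoms: none
Why: Directed ortho-metalation removes the proton flanked by the two chelating OMOM groups, and the aryllithium then displaces bromide at the primary carbon of prenyl bromide (SN2 alkylation).

**Step 4**
Reactants: 6 triisopropyl[3,5-bis(methoxymethoxy)-4-(3-methylbut-2-en-1-yl)phenoxy]silane
Product: 7 3,5-bis(methoxymethoxy)-4-(3-methylbut-2-en-1-yl)phenol
Conditions: Bu4NF, AcOH, THF, 0 °C → rt
Reagents that add atoms: none
Why: Fluoride-induced cleavage of the aryl silyl ether is driven by Si–F bond formation and the good phenoxide leaving group, and it leaves the MOM acetals and the alkene untouched.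

**Step 5**
Reactants: 7 3,5-bis(methoxymethoxy)-4-(3-methylbut-2-en-1-yl)phenol
Product: 8 2-iodo-3,5-bis(methoxymethoxy)-4-(3-methylbut-2-en-1-yl)phenol
Conditions: I2 (1.0 equiv), NaHCO3, THF–H2O, 0 °C
Reagents that add atoms: iodine, [I][I]
Why: In this electrophilic aromatic iodination through the phenoxide the two ortho positions are related by the mirror plane and the para position is blocked, so only one mono-iodide can form, and the trioxygenated ring should react well ahead of the prenyl alkene, which has no free neighbouring OH to trap an iodonium ion.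

**Step 6**
Reactants: 8 2-iodo-3,5-bis(methoxymethoxy)-4-(3-methylbut-2-en-1-yl)phenol
Product: 9 tert-butyl[2-iodo-3,5-bis(methoxymethoxy)-4-(3-methylbut-2-en-1-yl)phenoxy]dimethylsilane
Conditions: TBSCl, imidazole, DMF, rt
Reagents that add atoms: tert-butyldimethylsilyl chloride (TBSCl), CC(C)(C)[Si](C)(C)Cl
Why: Standard imidazole-promoted silylation masks the acidic phenol, which would otherwise quench the organozinc or trap the aroyl palladium species, and marks the future C8a oxygen as the only fluoride-labile aryl ether.

**Step 7**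
Reactants: 10 3,4-dihydrocoumarin
Product: 12 2-(3-hydroxy-3-methylbutyl)phenol, via ketone phenoxide 11 (not isolated)
Conditions: MeMgBr (3.5 equiv), THF, 0 °C → rt; then H2O, 0 °C
Reagents that add atoms: methylmagnesium bromide, C[Mg]Br
Why: Double Grignard addition to the aryl lactone opens the ring to the methyl ketone, which takes up a second methyl group, and a non-acidic quench avoids cyclodehydration to the chroman.

**Step 8**
Reactants: 12 2-(3-hydroxy-3-methylbutyl)phenol
Product: 13 4-bromo-2-(3-hydroxy-3-methylbutyl)phenol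
Conditions: NBS (1.0 equiv), MeCN, 0 °C
Reagents that add atoms: N-bromosuccinimide, O=C1CCC(=O)N1Br
Why: Electrophilic bromination of 2-alkylphenols with NBS in acetonitrile is para-selective with respect to the hydroxyl group, and it releases succinimide rather than free acid, so the tertiary alcohol is not ionised.

**Step 9**
Reactants: 13 4-bromo-2-(3-hydroxy-3-methylbutyl)phenol
Product: 14 4-[5-bromo-2-(methoxymethoxy)phenyl]-2-methylbutan-2-ol
Conditions: MOMCl (1.1 equiv), i-Pr2NEt, CH2Cl2, 0 °C
Reagents that add atoms: chloromethyl methyl ether (MOMCl), COCCl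
Why: With one equivalent of MOMCl at low temperature the acidic, unhindered phenol is O-alkylated much faster than the tertiary alcohol.

**Step 10**
Reactants: 14 4-[5-bromo-2-(methoxymethoxy)phenyl]-2-methylbutan-2-ol
Product: 15 {4-[5-bromo-2-(methoxymethoxy)phenyl]-2-methylbutan-2-yl}oxytriethylsilane
Conditions: TESCl, imidazole, DMAP (cat.), DMF, 40 °C
Reagents that add atoms: triethylsilyl chloride (TESCl), CC[Si](Cl)(CC)CC
Why: DMAP-assisted silylation with the small TES group is established for dimethylcarbinols, and the chloride is used instead of the triflate because silyl triflates attack aryl MOM ethers.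

**Step 11**
Reactants: 15 {4-[5-bromo-2-(methoxymethoxy)phenyl]-2-methylbutan-2-yl}oxytriethylsilane
Product: 17 [4-(methoxymethoxy)-3-(3-methyl-3-triethylsilyloxybutyl)phenyl]methanol, via aryllithium 16 (not isolated)
Conditions: n-BuLi (1.1 equiv), THF, −78 °C; dry (CH2O)n, −78 °C → rt; then H2O
Reagents that add atoms: paraformaldehyde (reacts as formaldehyde), C=O
Why: Bromine–lithium exchange is fast at −78 °C and spares the acetal and silyl ether, and the aryllithium adds to the formaldehyde released from the polymer on warming (hydroxymethylation).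

**Step 12**
Reactants: 17 [4-(methoxymethoxy)-3-(3-methyl-3-triethylsilyloxybutyl)phenyl]methanol
Product: 19 4-(chloromethyl)-1-(methoxymethoxy)-2-(3-methyl-3-triethylsilyloxybutyl)benzene, via benzylic mesylate 18 (not isolated)
Conditions: MsCl (1.2 equiv), Et3N (1.5 equiv), CH2Cl2, 0 °C → rt; used without storage
Reagents that add atoms: methanesulfonyl chloride, CS(=O)(=O)Cl
Why: Mesylation under basic conditions is followed by displacement with the chloride formed in the same flask, which is rapid for a para-alkoxybenzylic mesylate and avoids the acid that would cleave MOM or TES.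

**Step 13**
Reactants: 19 4-(chloromethyl)-1-(methoxymethoxy)-2-(3-methyl-3-triethylsilyloxybutyl)benzene
Product: 20 [4-(methoxymethoxy)-3-(3-methyl-3-triethylsilyloxybutyl)benzyl]zinc chloride (LiCl-complexed and titrated THF solution)
Conditions: Zn dust (activated, 1.5 equiv), LiCl (1.5 equiv), THF, 25 °C
Reagents that add atoms: zinc, [Zn]
Why: LiCl-assisted direct insertion of zinc into benzylic chlorides is a standard entry to benzylic zinc chlorides, since LiCl solubilises the organozinc and keeps Wurtz-type homocoupling low, and the acetal and silyl ether are inert.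

**Step 14**
Reactants: 9 tert-butyl[2-iodo-3,5-bis(methoxymethoxy)-4-(3-methylbut-2-en-1-yl)phenoxy]dimethylsilane; 20 [4-(methoxymethoxy)-3-(3-methyl-3-triethylsilyloxybutyl)benzyl]zinc chloride; 21 carbon monoxide
Product: 22 1-[2-(tert-butyldimethylsilyloxy)-4,6-bis(methoxymethoxy)-5-(3-methylbut-2-en-1-yl)phenyl]-2-[4-(methoxymethoxy)-3-(3-methyl-3-triethylsilyloxybutyl)phenyl]ethanone
Conditions: Pd(PPh3)4 (5 mol %), CO (5 bar), THF, 50 °C; 20 (1.6 equiv) dosed over 3 h
Reagents that add atoms: none
Why: Zerovalent palladium inserts into the C4a–I bond of 9, CO inserts into the aryl–palladium bond to give an aroyl complex of divalent palladium, the benzyl group passes from zinc to palladium, and reductive elimination forms C4–C3 and returns the catalyst. The reaction type is the carbonylative Negishi coupling of aryl iodides with organozinc halides, which is established for benzylic zinc reagents (giving 1,2-diarylethanones) and for aryl iodides with two ortho substituents. No ring is closed and no stereocentre is formed. The selectivity needed is ketone over the diarylmethane of direct coupling: the OTBS and OMOM groups beside C4a shield the aryl complex from transmetalation, migration of this crowded, electron-rich aryl group onto CO relieves strain, and CO pressure with slow dosing of 20 keeps CO in excess over the organozinc. The MOM, TBS and TES ethers and the prenyl alkene are inert to the mild organozinc, and the hindered ketone 22 should resist a second addition.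

**Step 15**
Reactants: 22 the protected deoxybenzoin of step 14
Product: 23 1-[2-hydroxy-4,6-bis(methoxymethoxy)-5-(3-methylbut-2-en-1-yl)phenyl]-2-[4-(methoxymethoxy)-3-(3-methyl-3-triethylsilyloxybutyl)phenyl]ethanone
Conditions: Bu4NF (1.05 equiv), AcOH (1.1 equiv), THF, 0 °C
Reagents that add atoms: none
Why: Buffered fluoride desilylation removes the aryl TBS ether ortho to the ketone far faster than the hindered tertiary alkyl TES ether, so only the C8a oxygen is freed.

**Step 16**
Reactants: 23 the 2-hydroxydeoxybenzoin of step 15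
Product: 25 5,7-bis(methoxymethoxy)-3-[4-(methoxymethoxy)-3-(3-methyl-3-triethylsilyloxybutyl)phenyl]-6-(3-methylbut-2-en-1-yl)-4H-chromen-4-one, via enaminone 24 (not isolated)
Conditions: Me2NCH(OMe)2 (4 equiv), toluene, 90 °C
Reagents that add atoms: N,N-dimethylformamide dimethyl acetal, COC(OC)N(C)C
Why: In this classical isoflavone synthesis from a 2-hydroxydeoxybenzoin the doubly activated CH2 condenses with the formamide acetal to an enaminone, and the only free phenol adds to its β-carbon and expels dimethylamine (6-endo addition–elimination), closing ring C as the 6-prenyl isomer.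

**Step 17**
Reactants: 25 the protected isoflavone of step 16
Product: 26 coloratanin A
Conditions: HCl (1.25 M in MeOH, substoichiometric), MeOH–THF, rt → 40 °C
Reagents that add atoms: none
Why: Acid-catalysed acetal exchange with methanol cleaves the three aryl MOM ethers and solvolysis at silicon removes the TES group without a cation at the tertiary carbon, under acid too dilute to protonate the prenyl alkene or ionise the tertiary alcohol toward chroman formation.

**Compound list**
1 | phloroglucinol | Oc1cc(O)cc(O)c1 | starting material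
2 | 3,5-bis(methoxymethoxy)phenol | COCOc1cc(O)cc(OCOC)c1 | intermediate
3 | [3,5-bis(methoxymethoxy)phenoxy]triisopropylsilane | COCOc1cc(OCOC)cc(O[Si](C(C)C)(C(C)C)C(C)C)c1 | intermediate
4 | prenyl bromide (1-bromo-3-methylbut-2-ene) | CC(C)=CCBr | starting material
5 | [2,6-bis(methoxymethoxy)-4-(triisopropylsilyloxy)phenyl]lithium | [Li]c1c(OCOC)cc(O[Si](C(C)C)(C(C)C)C(C)C)cc1OCOC | intermediate
6 | triisopropyl[3,5-bis(methoxymethoxy)-4-(3-methylbut-2-en-1-yl)phenoxy]silane | CC(C)=CCc1c(OCOC)cc(O[Si](C(C)C)(C(C)C)C(C)C)cc1OCOC | intermediate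
7 | 3,5-bis(methoxymethoxy)-4-(3-methylbut-2-en-1-yl)phenol | CC(C)=CCc1c(OCOC)cc(O)cc1OCOC | intermediate
8 | 2-iodo-3,5-bis(methoxymethoxy)-4-(3-methylbut-2-en-1-yl)phenol | CC(C)=CCc1c(OCOC)cc(O)c(I)c1OCOC | intermediate
9 | tert-butyl[2-iodo-3,5-bis(methoxymethoxy)-4-(3-methylbut-2-en-1-yl)phenoxy]dimethylsilane | COCOc1cc(O[Si](C)(C)C(C)(C)C)c(I)c(OCOC)c1CC=C(C)C | intermediate
10 | 3,4-dihydrocoumarin | O=C1CCc2ccccc2O1 | starting material
11 | bromomagnesium 2-(3-oxobutyl)phenoxide | CC(=O)CCc1ccccc1O[Mg]Br | intermediate
12 | 2-(3-hydroxy-3-methylbutyl)phenol | CC(C)(O)CCc1ccccc1O | intermediate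
13 | 4-bromo-2-(3-hydroxy-3-methylbutyl)phenol | CC(C)(O)CCc1cc(Br)ccc1O | intermediate
14 | 4-[5-bromo-2-(methoxymethoxy)phenyl]-2-methylbutan-2-ol | COCOc1ccc(Br)cc1CCC(C)(C)O | intermediate
15 | {4-[5-bromo-2-(methoxymethoxy)phenyl]-2-methylbutan-2-yl}oxytriethylsilane | COCOc1ccc(Br)cc1CCC(C)(C)O[Si](CC)(CC)CC | intermediate
16 | [4-(methoxymethoxy)-3-(3-methyl-3-triethylsilyloxybutyl)phenyl]lithium | [Li]c1ccc(OCOC)c(CCC(C)(C)O[Si](CC)(CC)CC)c1 | intermediate
17 | [4-(methoxymethoxy)-3-(3-methyl-3-triethylsilyloxybutyl)phenyl]methanol | OCc1ccc(OCOC)c(CCC(C)(C)O[Si](CC)(CC)CC)c1 | intermediate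
18 | 4-(methoxymethoxy)-3-(3-methyl-3-triethylsilyloxybutyl)benzyl methanesulfonate | CS(=O)(=O)OCc1ccc(OCOC)c(CCC(C)(C)O[Si](CC)(CC)CC)c1 | intermediate
19 | 4-(chloromethyl)-1-(methoxymethoxy)-2-(3-methyl-3-triethylsilyloxybutyl)benzene | ClCc1ccc(OCOC)c(CCC(C)(C)O[Si](CC)(CC)CC)c1 | intermediate
20 | [4-(methoxymethoxy)-3-(3-methyl-3-triethylsilyloxybutyl)benzyl]zinc chloride | Cl[Zn]Cc1ccc(OCOC)c(CCC(C)(C)O[Si](CC)(CC)CC)c1 | intermediate
21 | carbon monoxide | [C-]#[O+] | starting material
22 | 1-[2-(tert-butyldimethylsilyloxy)-4,6-bis(methoxymethoxy)-5-(3-methylbut-2-en-1-yl)phenyl]-2-[4-(methoxymethoxy)-3-(3-methyl-3-triethylsilyloxybutyl)phenyl]ethanone | COCOc1cc(O[Si](C)(C)C(C)(C)C)c(C(=O)Cc2ccc(OCOC)c(CCC(C)(C)O[Si](CC)(CC)CC)c2)c(OCOC)c1CC=C(C)C | intermediate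
23 | 1-[2-hydroxy-4,6-bis(methoxymethoxy)-5-(3-methylbut-2-en-1-yl)phenyl]-2-[4-(methoxymethoxy)-3-(3-methyl-3-triethylsilyloxybutyl)phenyl]ethanone | COCOc1cc(O)c(C(=O)Cc2ccc(OCOC)c(CCC(C)(C)O[Si](CC)(CC)CC)c2)c(OCOC)c1CC=C(C)C | intermediate
24 | (E)-3-(dimethylamino)-1-[2-hydroxy-4,6-bis(methoxymethoxy)-5-(3-methylbut-2-en-1-yl)phenyl]-2-[4-(methoxymethoxy)-3-(3-methyl-3-triethylsilyloxybutyl)phenyl]prop-2-en-1-one | COCOc1cc(O)c(C(=O)/C(=C/N(C)C)c2ccc(OCOC)c(CCC(C)(C)O[Si](CC)(CC)CC)c2)c(OCOC)c1CC=C(C)C | intermediate
25 | 5,7-bis(methoxymethoxy)-3-[4-(methoxymethoxy)-3-(3-methyl-3-triethylsilyloxybutyl)phenyl]-6-(3-methylbut-2-en-1-yl)-4H-chromen-4-one | COCOc1cc2occ(-c3ccc(OCOC)c(CCC(C)(C)O[Si](CC)(CC)CC)c3)c(=O)c2c(OCOC)c1CC=C(C)C | intermediate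
26 | coloratanin A, 5,7-dihydroxy-3-[4-hydroxy-3-(3-hydroxy-3-methylbutyl)phenyl]-6-(3-methylbut-2-en-1-yl)-4H-chromen-4-one | CC(C)=CCc1c(O)cc2occ(-c3ccc(O)c(CCC(C)(C)O)c3)c(=O)c2c1O | target

**Step count and risks**

Total step count: 17.
Longest linear sequence: 11 steps (steps 7–13, then 14–17). The ring A branch (steps 1–6) joins at step 14.

**1. Step 14.**
- What may go wrong: transmetalation to the aryl complex may outrun CO insertion (direct coupling). Oxidative addition into the crowded, electron-rich C4a–I bond may stall. The benzylzinc may be consumed by homocoupling or by deprotonation of the acidic CH2 of the product.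
- Fallback, from 9 and 20 back to 22: C4 enters as a formyl carbon and C4–C3 is made by carbonyl addition. Iodine–magnesium exchange of 9 with i-PrMgCl·LiCl (THF, −20 °C → 0 °C) should give the arylmagnesium chloride F1. Unlike a lithium species, F1 should not trigger migration of the neighbouring silyl group from oxygen to carbon. Quenching with DMF gives 2-(tert-butyldimethylsilyloxy)-4,6-bis(methoxymethoxy)-5-prenylbenzaldehyde F2. Addition of 20 to F2 (THF, 25 °C) should give the racemic 1,2-diarylethanol F3. Dess–Martin oxidation of F3 (CH2Cl2, 0 °C) delivers 22.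

**2. Step 5.**
- What may go wrong: electrophilic iodine may add to the electron-rich trisubstituted alkene, or a second iodination may occur at the remaining ortho position.
- Fallback, from 3 (through 5) back to 9: the side chain passes through the iodination as an allyl group, whose monosubstituted alkene is far less nucleophilic. It is converted to prenyl afterwards by olefin cross metathesis. Aryllithium 5 is alkylated with allyl bromide to the 4-allyl TIPS ether F4. Bu4NF/AcOH gives 4-allyl-3,5-bis(methoxymethoxy)phenol F5. I2/NaHCO3 gives the 4-allyl-2-iodophenol F6. TBSCl/imidazole gives its TBS ether F7. Cross metathesis of F7 with excess 2-methyl-2-butene (second-generation Grubbs catalyst, CH2Cl2, 40 °C) gives 9.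

**3. Step 17.**
- What may go wrong: acid may close the 5-OH or 7-OH onto the protonated prenyl group, or the 4′-OH onto the tertiary carbinol carbon, before the last MOM group is lost.
- Fallback, from 25 back to 26: the acetals are exchanged for silyl ethers under weakly basic conditions and all silicon is then removed with fluoride, so no Brønsted acid meets the free phenols. TESOTf and 2,2′-bipyridyl (CH2Cl2, 0 °C → rt) should convert the three aryl MOM ethers of 25 into aryl TES ethers, giving the tetrakis(triethylsilyl) ether F8. Bu4NF/AcOH (THF, rt) then releases 26.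

**Further compounds**
F1 | step 14 | [2-(tert-butyldimethylsilyloxy)-4,6-bis(methoxymethoxy)-5-(3-methylbut-2-en-1-yl)phenyl]magnesium chloride | Cl[Mg]c1c(O[Si](C)(C)C(C)(C)C)cc(OCOC)c(CC=C(C)C)c1OCOC
F2 | step 14 | 2-(tert-butyldimethylsilyloxy)-4,6-bis(methoxymethoxy)-5-(3-methylbut-2-en-1-yl)benzaldehyde | O=Cc1c(O[Si](C)(C)C(C)(C)C)cc(OCOC)c(CC=C(C)C)c1OCOC
F3 | step 14 | racemic 1-[2-(tert-butyldimethylsilyloxy)-4,6-bis(methoxymethoxy)-5-(3-methylbut-2-en-1-yl)phenyl]-2-[4-(methoxymethoxy)-3-(3-methyl-3-triethylsilyloxybutyl)phenyl]ethanol | OC(Cc1ccc(OCOC)c(CCC(C)(C)O[Si](CC)(CC)CC)c1)c1c(O[Si](C)(C)C(C)(C)C)cc(OCOC)c(CC=C(C)C)c1OCOC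
F4 | step 5 | [4-allyl-3,5-bis(methoxymethoxy)phenoxy]triisopropylsilane | C=CCc1c(OCOC)cc(O[Si](C(C)C)(C(C)C)C(C)C)cc1OCOC
F5 | step 5 | 4-allyl-3,5-bis(methoxymethoxy)phenol | C=CCc1c(OCOC)cc(O)cc1OCOC
F6 | step 5 | 4-allyl-2-iodo-3,5-bis(methoxymethoxy)phenol | C=CCc1c(OCOC)cc(O)c(I)c1OCOC
F7 | step 5 | [4-allyl-2-iodo-3,5-bis(methoxymethoxy)phenoxy](tert-butyl)dimethylsilane | C=CCc1c(OCOC)cc(O[Si](C)(C)C(C)(C)C)c(I)c1OCOC
F8 | step 17 | 6-(3-methylbut-2-en-1-yl)-5,7-bis(triethylsilyloxy)-3-[4-(triethylsilyloxy)-3-(3-methyl-3-triethylsilyloxybutyl)phenyl]-4H-chromen-4-one | CC(C)=CCc1c(O[Si](CC)(CC)CC)cc2occ(-c3ccc(O[Si](CC)(CC)CC)c(CCC(C)(C)O[Si](CC)(CC)CC)c3)c(=O)c2c1O[Si](CC)(CC)CC
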